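**Plan**

- Numbering used: C1 is the ring carbinol carbon; C2, C3=C4(CH3) (E), C5, C6, C7, C8(CH3)2, C9 and C10=C11(CH3) (Z) follow round the cycloundecadiene, and C11 is bonded to C1.
- Retrosynthetic cuts: the vanillate C–O bond; the ring bond C5–C6 (α-sulfonyl carbanion on C6, allylic chloride at C5); C1–C11 (alkenylchromium plus aldehyde); C10=C11 (Wittig); C7–C8 (radical conjugate addition).
- Enabling feature: C5 is the allylic CH2 of the C3=C4 alkene and C6 is a plain CH2 two bonds from the quaternary C8. One PhSO2 group on C6 therefore serves three times: as the acceptor that lets C8 be built, as the carbanion-stabilising group that closes the eleven-membered carbocycle onto C5, and as a group that is then reduced off.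
- Forward order: a sulfonyl Z-iodoalkene (C6–C11) and an E-aldehyde (C1–C5) are made separately and joined at C1–C11; the only ring is closed last at C5–C6; desulfonylation and acylation follow.
- Stereochemistry: C1 (R) from a ligand-controlled Nozaki–Hiyama–Kishi addition; Z-C10=C11 from the α-iodo ylide olefination; E-C3=C4 from SeO2 oxidation of the trans methyl group of a prenyl-type alkene; the SN2 ring closure touches neither alkene.

Key step: step 10

Remark: the C6 epimers formed in the ring closure are carried on together, because this centre disappears on desulfonylation; methyl 4-methylpent-3-enoate is taken as purchased (otherwise one esterification from the acid).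

**Step 1**
Reactants: 1 3-methylbut-3-en-1-ol; 2 phenyl vinyl sulfone
Product: 3 3,3-dimethyl-5-(phenylsulfonyl)pentan-1-ol
Conditions: Fe(acac)3 (30 mol %), PhSiH3, EtOH/ethylene glycol, 60 °C
Reagents that add atoms: none
Why: Mukaiyama-type hydrogen-atom-transfer Giese reaction, in which an iron hydride gives H to the terminal CH2 of 1 and the tertiary radical adds to the vinyl sulfone, so the quaternary carbon C8 is made with the sulfonyl helper already on C6.

**Step 2**
Reactants: 3 3,3-dimethyl-5-(phenylsulfonyl)pentan-1-ol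
Product: 4 3,3-dimethyl-5-(phenylsulfonyl)pentanal
Conditions: TEMPO (10 mol %), PhI(OAc)2, CH2Cl2, rt
Reagents that add atoms: none
Why: Oxoammonium (TEMPO) oxidation stops at the aldehyde and is non-basic, so the sulfone-bearing aldehyde should not undergo intramolecular aldol closure.

**Step 3**
Reactants: 4 3,3-dimethyl-5-(phenylsulfonyl)pentanal
Product: 5 {[(5Z)-6-iodo-3,3-dimethylhept-5-en-1-yl]sulfonyl}benzene
Conditions: EtPPh3I, n-BuLi, THF, rt; I2, −78 °C; NaN(SiMe3)2, −20 °C; then 4, −78 °C to rt
Reagents that add atoms: ethyltriphenylphosphonium iodide, CC[P+](c1ccccc1)(c1ccccc1)c1ccccc1.[I-]; iodine, II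
Why: Stork–Zhao-type Wittig olefination with the α-iodoethylidene ylide should give the Z-2-iodoalkene (iodine cis to the chain) under kinetic control at −78 °C, and the ylide is too weakly basic to deprotonate the sulfone.

**Step 4**
Reactants: 6 methyl 4-methylpent-3-enoate
Product: 7 methyl (3E)-5-hydroxy-4-methylpent-3-enoate
Conditions: SeO2 (cat.), t-BuOOH, CH2Cl2, rt
Reagents that add atoms: selenium dioxide, O=[Se]=O (oxygen carrier); tert-butyl hydroperoxide, CC(C)(C)OO (terminal oxidant)
Why: Riley allylic oxidation (ene reaction, then 2,3-sigmatropic shift) attacks the methyl group trans to the chain at the more substituted alkene carbon, which sets the E geometry of C3=C4.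

**Step 5**
Reactants: 7 methyl (3E)-5-hydroxy-4-methylpent-3-enoate
Product: 8 methyl (3E)-5-[(tert-butyldimethylsilyl)oxy]-4-methylpent-3-enoate
Conditions: TBSCl, imidazole, DMF, rt
Reagents that add atoms: tert-butyldimethylsilyl chloride, CC(C)(C)[Si](C)(C)Cl
Why: Standard silylation of the primary allylic alcohol, so that the C5 oxygen survives the hydride reduction and the chromium coupling.

**Step 6**
Reactants: 8 methyl (3E)-5-[(tert-butyldimethylsilyl)oxy]-4-methylpent-3-enoate
Product: 9 (3E)-5-[(tert-butyldimethylsilyl)oxy]-4-methylpent-3-enal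
Conditions: i-Bu2AlH (1.05 equiv), CH2Cl2, −78 °C; aq. potassium sodium tartrate
Reagents that add atoms: none
Why: Partial ester reduction through the aluminium hemiacetal, stable at −78 °C, should give the β,γ-unsaturated aldehyde, which is used at once so that the alkene does not move into conjugation.

**Step 7**
Reactants: 5 {[(5Z)-6-iodo-3,3-dimethylhept-5-en-1-yl]sulfonyl}benzene; 9 (3E)-5-[(tert-butyldimethylsilyl)oxy]-4-methylpent-3-enal
Product: 10 (2E,5R,6Z)-1-[(tert-butyldimethylsilyl)oxy]-2,6,9,9-tetramethyl-11-(phenylsulfonyl)undeca-2,6-dien-5-ol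
Conditions: CrCl2 (10 mol %), N-[2-(4-tert-butyl-4,5-dihydro-1,3-oxazol-2-yl)-6-methylphenyl]methanesulfonamide (the enantiomer that gives Si-face addition), 1,8-bis(dimethylamino)naphthalene, NiCl2(2,9-dimethyl-1,10-phenanthroline) (2 mol %), Mn, Cp2ZrCl2, LiCl, MeCN, rt
Reagents that add atoms: none
Why: Catalytic asymmetric Nozaki–Hiyama–Kishi reaction, in which zerovalent nickel activates the C–I bond, the alkenyl group passes to chromium with retention of the Z geometry, and the chiral sulfonamide ligand directs addition to the Si face of the aldehyde to set C1 as R; sulfone, silyl ether and alkenes are inert.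

**Step 8**
Reactants: 10 (2E,5R,6Z)-1-[(tert-butyldimethylsilyl)oxy]-2,6,9,9-tetramethyl-11-(phenylsulfonyl)undeca-2,6-dien-5-ol
Product: 11 (2E,5R,6Z)-2,6,9,9-tetramethyl-11-(phenylsulfonyl)undeca-2,6-diene-1,5-diol
Conditions: Bu4NF, THF, 0 °C
Reagents that add atoms: none
Why: Fluoride cleaves the primary allylic silyl ether and leaves the sulfone, both alkenes and the C1 stereocentre untouched.

**Step 9**
Reactants: 11 (2E,5R,6Z)-2,6,9,9-tetramethyl-11-(phenylsulfonyl)undeca-2,6-diene-1,5-diol
Product: 13 (2E,5R,6Z)-1-chloro-2,6,9,9-tetramethyl-11-(phenylsulfonyl)undeca-2,6-dien-5-ol, via allylic mesylate 12 (not isolated)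
Conditions: MsCl (1.05 equiv), 2,4,6-collidine, LiCl, DMF, 0 °C
Reagents that add atoms: methanesulfonyl chloride, CS(=O)(=O)Cl (sulfonate of 12); lithium chloride, [Li+].[Cl-] (chlorine of 13)
Why: The primary allylic hydroxyl is sulfonylated much faster than the hindered secondary one, and chloride displaces the mesylate in situ by SN2 at the primary carbon, so the E alkene should stay in place.

**Step 10**
Reactants: 13 (2E,5R,6Z)-1-chloro-2,6,9,9-tetramethyl-11-(phenylsulfonyl)undeca-2,6-dien-5-ol
Product: 15 (1R,2Z,9E)-2,5,5,9-tetramethyl-7-(phenylsulfonyl)cycloundeca-2,9-dien-1-ol (both C7 epimers), via dilithium alkoxide carbanion 14 (not isolated)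
Conditions: LiN(i-Pr)2 (2.2 equiv), THF (0.003 M), −78 to 0 °C; aq. NH4Cl
Reagents that add atoms: none
Why: Two equivalents of base give the lithium alkoxide and the C6 α-sulfonyl carbanion (14), which displaces chloride from the allylic carbon C5 in an intramolecular SN2 reaction at high dilution. The closest known reaction type is the macrocyclisation of sulfonyl- and cyanohydrin-stabilised carbanions onto allylic halides, used to close ten- to fourteen-membered terpenoid carbocycles. The cycloundecadiene ring is closed in the 11-exo-tet mode. The new stereocentre at C6 (ring position 7) is not controlled and need not be, since it is erased with the sulfonyl group in step 11. The step needs SN2 over SN2' attack, C- over O-alkylation and ring closure over oligomerisation: the unhindered primary C5 and the strain of the nine-membered SN2' alternative favour direct attack, the alkoxide cannot reach C5 because a six-membered ring through the E alkene is impossible, and the dilution disfavours intermolecular reaction. Because no allyl–metal intermediate is involved, the E geometry of C3=C4, the Z geometry of C10=C11 and the configuration of C1 should pass through unchanged.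

**Step 11**
Reactants: 15 (1R,2Z,9E)-2,5,5,9-tetramethyl-7-(phenylsulfonyl)cycloundeca-2,9-dien-1-ol
Product: 16 (1R,2Z,9E)-2,5,5,9-tetramethylcycloundeca-2,9-dien-1-ol
Conditions: Na/Hg (6 % Na), Na2HPO4, MeOH/THF, −20 °C
Reagents that add atoms: none
Why: Reductive desulfonylation by electron transfer cleaves the C6–S bond and protonates C6; isolated alkenes and the allylic alcohol are not reduced, and the low temperature with fast second electron transfer should keep the transient C6 radical from adding across the ring.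

**Step 12**
Reactants: 16 (1R,2Z,9E)-2,5,5,9-tetramethylcycloundeca-2,9-dien-1-ol; 17 4-acetoxy-3-methoxybenzoic acid
Product: 18 (1R,2Z,9E)-2,5,5,9-tetramethylcycloundeca-2,9-dien-1-yl 4-acetoxy-3-methoxybenzoate
Conditions: EDC·HCl, DMAP (0.2 equiv), CH2Cl2, 0 °C to rt
Reagents that add atoms: none
Why: Steglich esterification; the phenol is masked as its acetate so that only the carboxyl group acylates the hindered allylic alcohol, and the C1–O bond is not broken, so the configuration is retained.

**Step 13**
Reactants: 18 (1R,2Z,9E)-2,5,5,9-tetramethylcycloundeca-2,9-dien-1-yl 4-acetoxy-3-methoxybenzoate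
Product: 19 (1R,2Z,9E)-2,5,5,9-tetramethylcycloundeca-2,9-dien-1-yl 4-hydroxy-3-methoxybenzoate
Conditions: pyrrolidine, CH2Cl2, 0 °C
Reagents that add atoms: none
Why: Aminolysis removes the aryl acetate, which is far more electrophilic than the hindered aroyl ester of the secondary alcohol, and frees the phenol of the target.

**Compound list**

1 | 3-methylbut-3-en-1-ol | C=C(C)CCO | starting material
2 | phenyl vinyl sulfone | C=CS(=O)(=O)c1ccccc1 | starting material
3 | 3,3-dimethyl-5-(phenylsulfonyl)pentan-1-ol | OCCC(C)(C)CCS(=O)(=O)c1ccccc1 | intermediate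
4 | 3,3-dimethyl-5-(phenylsulfonyl)pentanal | O=CCC(C)(C)CCS(=O)(=O)c1ccccc1 | intermediate
5 | {[(5Z)-6-iodo-3,3-dimethylhept-5-en-1-yl]sulfonyl}benzene | C/C(I)=C/CC(C)(C)CCS(=O)(=O)c1ccccc1 | intermediate
6 | methyl 4-methylpent-3-enoate | COC(=O)CC=C(C)C | starting material
7 | methyl (3E)-5-hydroxy-4-methylpent-3-enoate | COC(=O)C/C=C(\C)CO | intermediate
8 | methyl (3E)-5-[(tert-butyldimethylsilyl)oxy]-4-methylpent-3-enoate | COC(=O)C/C=C(\C)CO[Si](C)(C)C(C)(C)C | intermediate
9 | (3E)-5-[(tert-butyldimethylsilyl)oxy]-4-methylpent-3-enal | O=CC/C=C(\C)CO[Si](C)(C)C(C)(C)C | intermediate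
10 | (2E,5R,6Z)-1-[(tert-butyldimethylsilyl)oxy]-2,6,9,9-tetramethyl-11-(phenylsulfonyl)undeca-2,6-dien-5-ol | O[C@@H](/C(C)=C\CC(C)(C)CCS(=O)(=O)c1ccccc1)C/C=C(\C)CO[Si](C)(C)C(C)(C)C | intermediate
11 | (2E,5R,6Z)-2,6,9,9-tetramethyl-11-(phenylsulfonyl)undeca-2,6-diene-1,5-diol | O[C@@H](/C(C)=C\CC(C)(C)CCS(=O)(=O)c1ccccc1)C/C=C(\C)CO | intermediate
12 | (2E,5R,6Z)-5-hydroxy-2,6,9,9-tetramethyl-11-(phenylsulfonyl)undeca-2,6-dien-1-yl methanesulfonate (not isolated) | O[C@@H](/C(C)=C\CC(C)(C)CCS(=O)(=O)c1ccccc1)C/C=C(\C)COS(C)(=O)=O | intermediate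
13 | (2E,5R,6Z)-1-chloro-2,6,9,9-tetramethyl-11-(phenylsulfonyl)undeca-2,6-dien-5-ol | O[C@@H](/C(C)=C\CC(C)(C)CCS(=O)(=O)c1ccccc1)C/C=C(\C)CCl | intermediate
14 | dilithium salt of 13: O5 alkoxide and carbanion at the sulfonyl-bearing carbon (not isolated) | [Li+].[Li+].[O-][C@@H](/C(C)=C\CC(C)(C)C[CH-]S(=O)(=O)c1ccccc1)C/C=C(\C)CCl | intermediate
15 | (1R,2Z,9E)-2,5,5,9-tetramethyl-7-(phenylsulfonyl)cycloundeca-2,9-dien-1-ol, both C7 epimers | O[C@@H]1C/C=C(\C)CC(S(=O)(=O)c2ccccc2)CC(C)(C)C/C=C\1C | intermediate
16 | (1R,2Z,9E)-2,5,5,9-tetramethylcycloundeca-2,9-dien-1-ol | O[C@@H]1C/C=C(\C)CCCC(C)(C)C/C=C\1C | intermediate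
17 | 4-acetoxy-3-methoxybenzoic acid | COc1cc(C(=O)O)ccc1OC(C)=O | starting material
18 | (1R,2Z,9E)-2,5,5,9-tetramethylcycloundeca-2,9-dien-1-yl 4-acetoxy-3-methoxybenzoate | COc1cc(C(=O)O[C@@H]2C/C=C(\C)CCCC(C)(C)C/C=C\2C)ccc1OC(C)=O | intermediate
19 | (1R,2Z,9E)-2,5,5,9-tetramethylcycloundeca-2,9-dien-1-yl 4-hydroxy-3-methoxybenzoate | COc1cc(C(=O)O[C@@H]2C/C=C(\C)CCCC(C)(C)C/C=C\2C)ccc1O | target

**Step count**

Total: 13 steps. Longest linear sequence: 10 steps (6 to 19 through steps 4–13, or equally 1 to 19 through steps 1–3 and 7–13).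

**Steps most likely to fail**

1. Step 10 (ring closure). Intermolecular alkylation to oligomers, or base-induced loss of HCl from the allylic chloride, may outrun closure of the strained eleven-membered ring. The fallback closes the same bond on a palladium template under neutral conditions with a doubly activated C6. It sets out from 10. Silylation of the C1 hydroxyl (TBSOTf, 2,6-lutidine) would give the bis(silyl) ether F1. Deprotonation with LiN(i-Pr)2 and sulfonylation with PhSO2F would give the geminal bis(sulfone) F2. HF·pyridine would remove only the primary silyl group to give the allylic alcohol F3, and ClCO2Me/pyridine would convert it into the allylic methyl carbonate F4. With Pd(PPh3)4 in hot THF at high dilution, zerovalent palladium ionises the carbonate, the methoxide released deprotonates the bis(sulfone), and attack at the primary allyl terminus of the syn π-allyl complex should give the E-configured macrocyclic bis(sulfone) F5 (Tsuji–Trost macrocyclisation). The C1 silyl ether is not a leaving group. Na/Hg with Na2HPO4 would remove both sulfonyl groups to give the silyl ether F6, and Bu4NF returns the route to 16.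

2. Step 7 (asymmetric coupling). Facial discrimination by the chromium–ligand complex may be too low for this unbranched, enolisable aldehyde, so that 10 is formed with insufficient enantiomeric purity. The fallback replaces catalyst-controlled addition by reagent-controlled reduction. Such 10 (or material from a ligand-free coupling) would be oxidised with Dess–Martin periodinane/NaHCO3 to the dienone F7. Corey–Bakshi–Shibata reduction with (S)-2-methyl-CBS-oxazaborolidine and catecholborane at −78 °C, with the α-methyl alkenyl group acting as the large substituent, is expected to return 10 as the R alcohol.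

3. Step 3 (iodo-olefination). Z selectivity may erode, or the sulfone may be deprotonated and add to the aldehyde in an intramolecular aldol reaction during the ylide step. The fallback avoids basic ylides. From 4, Corey–Fuchs dibromo-olefination (CBr4, PPh3) would give the dibromoalkene F8. Palladium-catalysed trans-selective Negishi methylation (Me2Zn, Pd(P(t-Bu)3)2) would replace the bromine trans to the chain and give the Z-bromoalkene F9. F9 would be used in place of 5 in the coupling of step 7, so the route is rejoined at 10.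

**Further compounds**

F1 | step 10 | (2E,5R,6Z)-1,5-bis[(tert-butyldimethylsilyl)oxy]-2,6,9,9-tetramethyl-11-(phenylsulfonyl)undeca-2,6-diene | CC(C)(C)[Si](C)(C)O[C@@H](/C(C)=C\CC(C)(C)CCS(=O)(=O)c1ccccc1)C/C=C(\C)CO[Si](C)(C)C(C)(C)C
F2 | step 10 | (2E,5R,6Z)-1,5-bis[(tert-butyldimethylsilyl)oxy]-2,6,9,9-tetramethyl-11,11-bis(phenylsulfonyl)undeca-2,6-diene | CC(C)(C)[Si](C)(C)O[C@@H](/C(C)=C\CC(C)(C)CC(S(=O)(=O)c1ccccc1)S(=O)(=O)c1ccccc1)C/C=C(\C)CO[Si](C)(C)C(C)(C)C
F3 | step 10 | (2E,5R,6Z)-5-[(tert-butyldimethylsilyl)oxy]-2,6,9,9-tetramethyl-11,11-bis(phenylsulfonyl)undeca-2,6-dien-1-ol | CC(C)(C)[Si](C)(C)O[C@@H](/C(C)=C\CC(C)(C)CC(S(=O)(=O)c1ccccc1)S(=O)(=O)c1ccccc1)C/C=C(\C)CO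
F4 | step 10 | (2E,5R,6Z)-5-[(tert-butyldimethylsilyl)oxy]-2,6,9,9-tetramethyl-11,11-bis(phenylsulfonyl)undeca-2,6-dien-1-yl methyl carbonate | CC(C)(C)[Si](C)(C)O[C@@H](/C(C)=C\CC(C)(C)CC(S(=O)(=O)c1ccccc1)S(=O)(=O)c1ccccc1)C/C=C(\C)COC(=O)OC
F5 | step 10 | tert-butyldimethyl{[(1R,2Z,9E)-2,5,5,9-tetramethyl-7,7-bis(phenylsulfonyl)cycloundeca-2,9-dien-1-yl]oxy}silane | CC(C)(C)[Si](C)(C)O[C@@H]1C/C=C(\C)CC(S(=O)(=O)c2ccccc2)(S(=O)(=O)c2ccccc2)CC(C)(C)C/C=C\1C
F6 | step 10 | tert-butyldimethyl{[(1R,2Z,9E)-2,5,5,9-tetramethylcycloundeca-2,9-dien-1-yl]oxy}silane | CC(C)(C)[Si](C)(C)O[C@@H]1C/C=C(\C)CCCC(C)(C)C/C=C\1C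
F7 | step 7 | (2E,6Z)-1-[(tert-butyldimethylsilyl)oxy]-2,6,9,9-tetramethyl-11-(phenylsulfonyl)undeca-2,6-dien-5-one | O=C(/C(C)=C\CC(C)(C)CCS(=O)(=O)c1ccccc1)C/C=C(\C)CO[Si](C)(C)C(C)(C)C
F8 | step 3 | [(6,6-dibromo-3,3-dimethylhex-5-en-1-yl)sulfonyl]benzene | BrC(Br)=CCC(C)(C)CCS(=O)(=O)c1ccccc1
F9 | step 3 | {[(5Z)-6-bromo-3,3-dimethylhept-5-en-1-yl]sulfonyl}benzene | C/C(Br)=C/CC(C)(C)CCS(=O)(=O)c1ccccc1
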